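**Plan**

Numbering: C7 and C7' are the benzylic CH groups, C8 is the carbinol and C8' the CH of the ring fusion, C9 is the OCH2 on C8 and C9' the OCH2 on C8'. Ring A is C7'–O1–C9–C8–C8' and ring B is C7–O2–C9'–C8'–C8.
Enabling feature: C8 is a tertiary alcohol bonded to C7 of ring B, to the fusion carbon C8' and to C9, which carries O1 of ring A. With C9 at the lactone level this is an α-hydroxy ester, the mark of a 1,2-dione in which an alkoxide (O1) added to one carbonyl (C9) and the flanking carbon (C7) moved to the other (C8).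
Cuts, in retrosynthetic order: both phenolic O–benzyl bonds; C9H2 back to C9=O; O1–C9 and C7–C8 together, which reconnects C7 to C9 and unfolds both rings into a 2-aryl-5-[aryl(hydroxy)methyl]oxane-3,4-dione; the C9 oxygen (Rubottom); C8'–C7' (aldol); C7–C9 and O2–C9' (hetero-Diels–Alder).
Forward: the pyran is built first, the C7' side chain is attached and C9 is oxidised. One operation then closes ring A as a lactone and contracts the pyran to ring B, and C9 is finally reduced to CH2 with O1–C7' left intact.
Stereochemistry: C7 comes from the cycloaddition catalyst. C8' and C7' come from C7 through an equilibrating, chelated anti aldol (2,5-trans pyranone). C8 comes from C8', because only a cis-fused bicycle can form.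

Key step: step 9

Ar = 4-(benzyloxy)-3,5-dimethoxyphenyl. Pyran locants in 6–15: ring O = O2, C2 = C7, C3 = C9, C4 = C8, C5 = C8', C6 = C9'.
Assumption: (S)-BINOL–Ti(OiPr)4 is taken to direct the diene to the Si face of aldehyde 3, the sense it shows in related additions of π-nucleophiles to aromatic aldehydes. If the opposite sense is found, (R)-BINOL is used and nothing else changes.

**Step 1**
Reactants: 1 syringaldehyde; 2 benzyl bromide
Product: 3 4-(benzyloxy)-3,5-dimethoxybenzaldehyde
Conditions: K2CO3, DMF, 60 °C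
Reagents that add atoms: none
Why: Williamson ether synthesis on the acidic phenol with a reactive benzylic bromide should be clean, and it masks the phenol against every base, hydride and oxidant used later.

**Step 2**
Reactants: 3 4-(benzyloxy)-3,5-dimethoxybenzaldehyde; 4 (E)-1-methoxy-3-(trimethylsilyloxy)buta-1,3-diene
Product: 6 (S)-2-Ar-2,3-dihydro-4H-pyran-4-one, via silylated Mukaiyama aldol adduct 5 (not isolated)
Conditions: (S)-BINOL (20 mol %), Ti(OiPr)4 (10 mol %), 4 Å molecular sieves, Et2O, −20 °C; then CF3CO2H, CH2Cl2, 0 °C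
Reagents that add atoms: none
Why: This is a catalytic asymmetric hetero-Diels–Alder reaction in its stepwise Mukaiyama aldol/cyclisation form, well established for aromatic aldehydes with this diene; the BINOL–titanium complex shields one aldehyde face so that C7 is set (S in 6, the spatial arrangement of C7 in the target), and acid closes 5 by oxa-Michael addition with loss of methanol.

**Step 3**
Reactants: 6 (S)-2-Ar-2,3-dihydro-4H-pyran-4-one; 3 4-(benzyloxy)-3,5-dimethoxybenzaldehyde
Product: 8 (2S,5R)-2-Ar-5-[(S)-Ar(hydroxy)methyl]oxan-4-one (2,5-trans, anti aldol), via lithium enolate 7 (not isolated)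
Conditions: LiBH(s-Bu)3 (1.05 equiv), THF, −78 °C; ZnCl2 (1.1 equiv), then 3, −78 → −10 °C; AcOH
Reagents that add atoms: none
Why: In this reductive aldol reaction 1,4-hydride delivery to the vinylogous ester gives the C4–C5 enolate regiospecifically, and the addition is left to equilibrate through the zinc chelate, in which the side chain is equatorial on the pyranone (2,5-trans, sets C8') and the aryl group equatorial on the chelate ring (anti, also the preference of the Zimmerman–Traxler chair of a ring-locked E enolate, sets C7'), minor isomers being removed by chromatography.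

**Step 4**
Reactants: 8 (2S,5R)-2-Ar-5-[(S)-Ar(hydroxy)methyl]oxan-4-one
Product: 9 (2S,5R)-2-Ar-5-[(S)-Ar(triethylsilyloxy)methyl]oxan-4-one
Conditions: Et3SiCl, imidazole, DMF, 0 °C → rt
Reagents that add atoms: chlorotriethylsilane, CC[Si](Cl)(CC)CC
Why: Standard silylation of a secondary alcohol blocks retro-aldol cleavage and keeps the benzylic carbinol out of the two oxidations to come, and the triethylsilyl group can later be removed under very mild conditions.

**Step 5**
Reactants: 9 (2S,5R)-2-Ar-5-[(S)-Ar(triethylsilyloxy)methyl]oxan-4-one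
Product: 10 C3=C4 trimethylsilyl enol ether of 9, (2S,5R)-2-Ar-5-[(S)-Ar(triethylsilyloxy)methyl]-4-(trimethylsilyloxy)-5,6-dihydro-2H-pyran
Conditions: LiN(i-Pr)2, Me3SiCl (present from the start), THF, −78 °C
Reagents that add atoms: chlorotrimethylsilane, C[Si](C)(C)Cl
Why: Kinetic deprotonation with in situ silyl trapping should take the C3 methylene rather than the tertiary, side-chain-shielded C5–H, giving the C3=C4 silyl enol ether without touching C8' and without β-elimination of the silyloxy group.

**Step 6**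
Reactants: 10 C3=C4 trimethylsilyl enol ether of 9
Product: 12 (2R,3R,5R)-2-Ar-3-hydroxy-5-[(S)-Ar(triethylsilyloxy)methyl]oxan-4-one (3-OH trans to the 2-aryl group), via 3-trimethylsilyloxy ketone 11 (not isolated)
Conditions: mCPBA, CH2Cl2, −20 → 0 °C; then aq citric acid, THF, 0 °C
Reagents that add atoms: 3-chloroperoxybenzoic acid, OOC(=O)c1cccc(Cl)c1
Why: In the Rubottom oxidation the peracid epoxidises the electron-rich enol ether on the face away from the C2 aryl group, silyl migration gives 11, and mild acid frees the C3 hydroxyl while the bulkier triethylsilyl ether stays, the C3 configuration being of no consequence because step 7 erases it.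

**Step 7**
Reactants: 12 (2R,3R,5R)-2-Ar-3-hydroxy-5-[(S)-Ar(triethylsilyloxy)methyl]oxan-4-one
Product: 13 (2R,5R)-2-Ar-5-[(S)-Ar(triethylsilyloxy)methyl]oxane-3,4-dione
Conditions: Dess–Martin periodinane, CH2Cl2, 0 °C → rt; filtration through neutral silica, used at once
Reagents that add atoms: none
Why: Dess–Martin oxidation turns α-hydroxy ketones into 1,2-diketones under non-basic, non-aqueous conditions, as a dione with acidic C2–H and C5–H requires, and no new stereocentre is formed.

**Step 8**
Reactants: 13 (2R,5R)-2-Ar-5-[(S)-Ar(triethylsilyloxy)methyl]oxane-3,4-dione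
Product: 14 (2R,5R)-2-Ar-5-[(S)-Ar(hydroxy)methyl]oxane-3,4-dione
Conditions: HF·pyridine, THF, 0 °C
Reagents that add atoms: none
Why: Fluoride cleavage of a triethylsilyl ether in a weakly acidic medium frees the C7' hydroxyl without generating an alkoxide, so C7 and C8' are not exposed to an enolising base.

**Step 9**
Reactants: 14 (2R,5R)-2-Ar-5-[(S)-Ar(hydroxy)methyl]oxane-3,4-dione
Product: 16 (1R,2R,5R,6S)-2,6-di-Ar-1-hydroxy-3,7-dioxabicyclo[3.3.0]octan-8-one (C9 lactone; 7R,8R,7'S,8'R), via bridged hemiketal 15 (not isolated)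
Conditions: THF, 0 °C, 30 min; LiN(SiMe3)2 (1.05 equiv), −78 → 0 °C; AcOH
Reagents that add atoms: none
Why: Proposed new method: in 14 the C7' hydroxyl can reach only the C3 carbonyl (addition to C4 would need a four-membered ring), and its 5-exo-trig addition gives the bridged hemiketal 15, whose lithium alkoxide then drives the benzylic, oxygen-bearing C2 (C7) with its bonding pair from C3 onto the adjacent C4 carbonyl, so that C3 becomes the lactone carbonyl C9 and C4 the carbinol C8. The closest known reaction types are the benzilic ester rearrangement of cyclic 1,2-diones with an external alkoxide, which contracts the ring, and the anionic α-ketol rearrangement; a tethered alkoxide acting on an enolisable oxane-3,4-dione has not been shown. Ring A closes by the 5-exo-trig hemiketalisation (O1–C9) and is kept as the γ-lactone, while ring B is not cyclised separately but arises from the six-membered pyran through the 1,2-shift that replaces C7–C9 by C7–C8. C8, the only new stereocentre, is dictated by C8': the O1–C7' bridge covers one face of the C4 carbonyl, C7 reaches C8 from the other, only the cis-fused bicyclo[3.3.0] skeleton can result, C7 migrates with retention, and the anti configuration of 14 places the C7' aryl group exo on the bridge. The step needs addition and shift to outrun enolisation at C7 and C8' and retro-aldol loss of 3, and 15 itself provides this, since its C7–H is no longer next to a carbonyl, its C8'–H sits at a bridgehead where an enolate would violate Bredt's rule, and its C7' oxygen is tied up. For that reason the base is added at −78 °C only after 14 has been allowed to settle into 15, and Li+ bridging the hemiketal oxygen and the nearly eclipsed C4 carbonyl oxygen should hold the ring closed and polarise the acceptor.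

**Step 10**
Reactants: 16 (1R,2R,5R,6S)-2,6-di-Ar-1-hydroxy-3,7-dioxabicyclo[3.3.0]octan-8-one
Product: 17 (1R,2R,5R,6S)-2,6-di-Ar-3,7-dioxabicyclo[3.3.0]octane-1,8-diol (lactol, mixture of anomers at C9)
Conditions: i-Bu2AlH (2.5 equiv), CH2Cl2, −78 °C; aq potassium sodium tartrate
Reagents that add atoms: none
Why: Partial reduction of a γ-lactone to the lactol with i-Bu2AlH at low temperature is standard, the first equivalent being consumed by the C8 hydroxyl, whose aluminium alkoxide helps to hold the tetrahedral intermediate, and the anomeric centre is erased in step 11.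

**Step 11**
Reactants: 17 (1R,2R,5R,6S)-2,6-di-Ar-3,7-dioxabicyclo[3.3.0]octane-1,8-diol
Product: 18 (1S,2R,5R,6S)-2,6-di-Ar-3,7-dioxabicyclo[3.3.0]octan-1-ol (dibenzyl ether of the target)
Conditions: Et3SiH, BF3·OEt2, CH2Cl2, −78 → −40 °C
Reagents that add atoms: none
Why: Ionic reduction of the lactol (silane capture of the oxocarbenium ion) removes the anomeric hydroxyl and leaves O1–C7' intact, so C7' keeps its configuration, while the low temperature and the weak donor character of a 4-benzyloxy group twisted between two methoxy groups should keep the C7–O2 and C7'–O1 bonds from ionising.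

**Step 12**
Reactants: 18 (1S,2R,5R,6S)-2,6-di-Ar-3,7-dioxabicyclo[3.3.0]octan-1-ol
Product: 19 8-hydroxysyringaresinol (7R,8S,7'S,8'R)
Conditions: H2 (1 atm), 10 % Pd/C, EtOAc, rt, stopped after two equivalents of H2
Reagents that add atoms: none
Why: Catalytic hydrogenolysis cleaves aryl benzyl ethers much faster than the two ring benzylic C–O bonds, so stopping after two equivalents of hydrogen should release both phenols and leave all four stereocentres untouched.

**Compound list**

1 | syringaldehyde | COc1cc(C=O)cc(OC)c1O | starting material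
2 | benzyl bromide | BrCc1ccccc1 | starting material
3 | 4-(benzyloxy)-3,5-dimethoxybenzaldehyde | COc1cc(C=O)cc(OC)c1OCc1ccccc1 | intermediate
4 | (E)-1-methoxy-3-(trimethylsilyloxy)buta-1,3-diene | CO/C=C/C(=C)O[Si](C)(C)C | starting material
5 | (S,E)-5-Ar-1-methoxy-5-(trimethylsilyloxy)pent-1-en-3-one | CO/C=C/C(=O)C[C@H](O[Si](C)(C)C)c1cc(OC)c(OCc2ccccc2)c(OC)c1 | intermediate
6 | (S)-2-Ar-2,3-dihydro-4H-pyran-4-one | O=C1C=CO[C@H](c2cc(OC)c(OCc3ccccc3)c(OC)c2)C1 | intermediate
7 | lithium (S)-2-Ar-3,6-dihydro-2H-pyran-4-olate (C4–C5 enolate) | [Li+].[O-]C1=CCO[C@H](c2cc(OC)c(OCc3ccccc3)c(OC)c2)C1 | intermediate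
8 | (2S,5R)-2-Ar-5-[(S)-Ar(hydroxy)methyl]oxan-4-one | O=C1C[C@@H](c2cc(OC)c(OCc3ccccc3)c(OC)c2)OC[C@@H]1[C@H](O)c1cc(OC)c(OCc2ccccc2)c(OC)c1 | intermediate
9 | (2S,5R)-2-Ar-5-[(S)-Ar(triethylsilyloxy)methyl]oxan-4-one | O=C1C[C@@H](c2cc(OC)c(OCc3ccccc3)c(OC)c2)OC[C@@H]1[C@H](O[Si](CC)(CC)CC)c1cc(OC)c(OCc2ccccc2)c(OC)c1 | intermediate
10 | (2S,5R)-2-Ar-5-[(S)-Ar(triethylsilyloxy)methyl]-4-(trimethylsilyloxy)-5,6-dihydro-2H-pyran | C[Si](C)(C)OC1=C[C@@H](c2cc(OC)c(OCc3ccccc3)c(OC)c2)OC[C@@H]1[C@H](O[Si](CC)(CC)CC)c1cc(OC)c(OCc2ccccc2)c(OC)c1 | intermediate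
11 | (2R,3R,5R)-2-Ar-5-[(S)-Ar(triethylsilyloxy)methyl]-3-(trimethylsilyloxy)oxan-4-one | O=C1[C@H](O[Si](C)(C)C)[C@@H](c2cc(OC)c(OCc3ccccc3)c(OC)c2)OC[C@@H]1[C@H](O[Si](CC)(CC)CC)c1cc(OC)c(OCc2ccccc2)c(OC)c1 | intermediate
12 | (2R,3R,5R)-2-Ar-3-hydroxy-5-[(S)-Ar(triethylsilyloxy)methyl]oxan-4-one | O=C1[C@H](O)[C@@H](c2cc(OC)c(OCc3ccccc3)c(OC)c2)OC[C@@H]1[C@H](O[Si](CC)(CC)CC)c1cc(OC)c(OCc2ccccc2)c(OC)c1 | intermediate
13 | (2R,5R)-2-Ar-5-[(S)-Ar(triethylsilyloxy)methyl]oxane-3,4-dione | O=C1C(=O)[C@@H]([C@H](O[Si](CC)(CC)CC)c2cc(OC)c(OCc3ccccc3)c(OC)c2)CO[C@@H]1c1cc(OC)c(OCc2ccccc2)c(OC)c1 | intermediate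
14 | (2R,5R)-2-Ar-5-[(S)-Ar(hydroxy)methyl]oxane-3,4-dione | O=C1C(=O)[C@@H]([C@H](O)c2cc(OC)c(OCc3ccccc3)c(OC)c2)CO[C@@H]1c1cc(OC)c(OCc2ccccc2)c(OC)c1 | intermediate
15 | (1R,4R,5R,7S)-4,7-di-Ar-5-hydroxy-3,6-dioxabicyclo[3.2.1]octan-8-one (bridged hemiketal, C7' aryl exo) | O=C1[C@]2(O)O[C@H](c3cc(OC)c(OCc4ccccc4)c(OC)c3)[C@H]1CO[C@@H]2c1cc(OC)c(OCc2ccccc2)c(OC)c1 | intermediate
16 | (1R,2R,5R,6S)-2,6-di-Ar-1-hydroxy-3,7-dioxabicyclo[3.3.0]octan-8-one | COc1cc([C@H]2OC(=O)[C@]3(O)[C@@H](c4cc(OC)c(OCc5ccccc5)c(OC)c4)OC[C@H]23)cc(OC)c1OCc1ccccc1 | intermediate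
17 | (1R,2R,5R,6S)-2,6-di-Ar-3,7-dioxabicyclo[3.3.0]octane-1,8-diol (anomers at C9) | COc1cc([C@H]2OC(O)[C@]3(O)[C@@H](c4cc(OC)c(OCc5ccccc5)c(OC)c4)OC[C@H]23)cc(OC)c1OCc1ccccc1 | intermediate
18 | (1S,2R,5R,6S)-2,6-di-Ar-3,7-dioxabicyclo[3.3.0]octan-1-ol | COc1cc([C@H]2OC[C@]3(O)[C@@H](c4cc(OC)c(OCc5ccccc5)c(OC)c4)OC[C@H]23)cc(OC)c1OCc1ccccc1 | intermediate
19 | 8-hydroxysyringaresinol | COc1cc([C@H]2OC[C@]3(O)[C@@H](c4cc(OC)c(O)c(OC)c4)OC[C@H]23)cc(OC)c1O | target

Total step count: 12. Longest linear sequence: 12 steps (1 → 19; aldehyde 3 is used twice).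

**Steps most likely to fail**

Step 9. Reopening of the hemiketal alkoxide may be followed by proton loss from C7, which gives the conjugated enolate, or by retro-aldol cleavage of C8'–C7'. Either process could be faster than the 1,2-shift, and the first also erodes C7. The fallback uses known chemistry only, sets out from 9 and returns at 16. It contracts the ring by a Wolff rearrangement and adds the C8 oxygen afterwards.
- Kinetic trifluoroacetylation of 9 at C3 (LiN(SiMe3)2, CF3CO2CH2CF3, THF, −78 °C) should give the trifluoroacetyl ketone F1.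
- Detrifluoroacetylative diazo transfer (MsN3, Et3N, MeCN) should give the 3-diazo ketone F2.
- Buffered desilylation (Bu4NF, AcOH, THF) should give the hydroxy diazo ketone F3.
- Irradiation (365 nm, CH2Cl2) should trigger the Wolff rearrangement, C5 (C8') migrating with retention to C3.
- The ketene F4 is captured by the C7' hydroxyl to give the cis-fused lactone F5, in which pyran C3 has become C8 and C4 has become C9.
- Enolate hydroxylation from the convex face (KN(SiMe3)2, THF, −78 °C; 2-(phenylsulfonyl)-3-phenyloxaziridine) then leads to 16.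

Step 7. During oxidation or handling the protected dione may tautomerise to the enol conjugated with O2 and the aryl group (C2=C3), which erases C7, and it may also hydrate. The fallback sets out from 12 and returns at 14. The silyl ether is removed first (HF·pyridine, THF, 0 °C) to give the dihydroxy ketone F6. The α-ketol alone is then oxidised with Cu(OAc)2 in MeOH, an oxidant that works through the enediolate of an acyloin and leaves an isolated benzylic alcohol alone. In this way 14 is formed with its hydroxyl already free and can be intercepted at once as 15, so no protected open dione is ever handled.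

Step 3. Kinetic axial attack on the enolate favours the 2,5-cis isomer. If equilibration through the zinc chelate is incomplete, or is accompanied by enolate scrambling or retro-oxa-Michael opening, facial and anti/syn control would be poor. The fallback sets out from 6 and returns at 8. It makes the C8'–C7' bond at the sp2 stage and sets C8' by protonation.
- α-Iodination of 6 (iodine, pyridine, CH2Cl2) should give the 5-iodo enone F7.
- An asymmetric Nozaki–Hiyama–Kishi coupling with 3 (CrCl2, NiCl2 cat., chiral oxazoline–sulfonamide ligand, Et3N, THF) should give the allylic alcohol F8, with C7' fixed by the ligand.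
- Conjugate reduction (excess LiBH(s-Bu)3, THF, −78 °C) followed by axial protonation of the enolate places the side chain equatorial. This is the 2,5-trans arrangement of 8 and also the thermodynamic outcome.

**Further compounds**

F1 | step 9 | (2S,5R)-2-Ar-5-[(S)-Ar(triethylsilyloxy)methyl]-3-(trifluoroacetyl)oxan-4-one (C3 stereolabile, largely enolised) | O=C1C(C(=O)C(F)(F)F)[C@@H](c2cc(OC)c(OCc3ccccc3)c(OC)c2)OC[C@@H]1[C@H](O[Si](CC)(CC)CC)c1cc(OC)c(OCc2ccccc2)c(OC)c1
F2 | step 9 | (2R,5R)-2-Ar-3-diazo-5-[(S)-Ar(triethylsilyloxy)methyl]oxan-4-one | O=C1C(=[N+]=[N-])[C@@H](c2cc(OC)c(OCc3ccccc3)c(OC)c2)OC[C@@H]1[C@H](O[Si](CC)(CC)CC)c1cc(OC)c(OCc2ccccc2)c(OC)c1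
F3 | step 9 | (2R,5R)-2-Ar-3-diazo-5-[(S)-Ar(hydroxy)methyl]oxan-4-one | O=C1C(=[N+]=[N-])[C@@H](c2cc(OC)c(OCc3ccccc3)c(OC)c2)OC[C@@H]1[C@H](O)c1cc(OC)c(OCc2ccccc2)c(OC)c1
F4 | step 9 | ketene, 2-Ar-4-[(S)-Ar(hydroxy)methyl]oxolan-3-ylidenemethanone (2,4-trans) | O=C=C1[C@@H](c2cc(OC)c(OCc3ccccc3)c(OC)c2)OC[C@@H]1[C@H](O)c1cc(OC)c(OCc2ccccc2)c(OC)c1
F5 | step 9 | (1S,2S,5R,6S)-2,6-di-Ar-3,7-dioxabicyclo[3.3.0]octan-8-one | COc1cc([C@H]2OC(=O)[C@@H]3[C@@H](c4cc(OC)c(OCc5ccccc5)c(OC)c4)OC[C@H]23)cc(OC)c1OCc1ccccc1
F6 | step 7 | (2R,3R,5R)-2-Ar-3-hydroxy-5-[(S)-Ar(hydroxy)methyl]oxan-4-one | O=C1[C@H](O)[C@@H](c2cc(OC)c(OCc3ccccc3)c(OC)c2)OC[C@@H]1[C@H](O)c1cc(OC)c(OCc2ccccc2)c(OC)c1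
F7 | step 3 | (S)-2-Ar-5-iodo-2,3-dihydro-4H-pyran-4-one | O=C1C(I)=CO[C@H](c2cc(OC)c(OCc3ccccc3)c(OC)c2)C1
F8 | step 3 | (S)-2-Ar-5-[(R)-Ar(hydroxy)methyl]-2,3-dihydro-4H-pyran-4-one | O=C1C([C@H](O)c2cc(OC)c(OCc3ccccc3)c(OC)c2)=CO[C@H](c2cc(OC)c(OCc3ccccc3)c(OC)c2)C1
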